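## Retrosynthetic overview

1. Target 23 ⇐ enantiotopic-ring-selective C–H hydroxylation (the new step) of the achiral meso diolide 21, whose two arenes are identical. This last step creates ring B and fixes the absolute configuration.
2. 21 ⇐ hexabenzyl meso diolide 20 ⇐ 12-membered ring closed by Mitsunobu macrolactonisation (inversion) of seco acid 19. The first ester bond comes from an intermolecular Mitsunobu reaction (inversion) of acid 16 with alcohol 11.
3. 11 and 16 ⇐ enantiomeric erythro 1-benzyloxy-2-hydroxypropyl bromoarenes 8 and 13 ⇐ Shi epoxidation of one (E)-propenylarene 6 with either enantiomer of the ketone, then benzylic anti-opening with BnOH. The carboxyl group comes from Br/Li exchange and CO2.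
4. 6 ⇐ methyl 4-O-methylgallate 1; the gallate carbonyl carbon becomes the benzylic carbon.
5. Ring order: both arenes are bought, the macrocycle is formed in step 17, and ring B receives its extra oxygen last (step 19).

The enantiomer of the sparteine ligand in step 19 is chosen so that it steers the copper oxidant to the arene next to the (R)-carbinol; both enantiomers are commercial.

## Route

Step 1
Reactants: 1 methyl 3,5-dihydroxy-4-methoxybenzoate
Product: 2 methyl 3,5-bis(benzyloxy)-4-methoxybenzoate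
Conditions: BnBr, K2CO3, DMF, 60 °C
Reagents that add atoms: benzyl bromide BrCc1ccccc1
Why: Williamson O-alkylation of both phenols; the benzyl ethers survive all later steps and are removed together in step 18.

Step 2
Reactants: 2 methyl 3,5-bis(benzyloxy)-4-methoxybenzoate
Product: 3 [3,5-bis(benzyloxy)-4-methoxyphenyl]methanol
Conditions: LiAlH4, THF, 0 °C
Reagents that add atoms: none
Why: hydride reduction of an ester to the primary alcohol; aryl benzyl ethers are inert.

Step 3
Reactants: 3 [3,5-bis(benzyloxy)-4-methoxyphenyl]methanol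
Product: 4 3,5-bis(benzyloxy)-4-methoxybenzaldehyde
Conditions: MnO2, CH2Cl2, rt
Reagents that add atoms: none
Why: MnO2 oxidation of a benzylic alcohol stops cleanly at the aldehyde.

Step 4
Reactants: 4 3,5-bis(benzyloxy)-4-methoxybenzaldehyde
Product: 5 3,5-bis(benzyloxy)-2-bromo-4-methoxybenzaldehyde
Conditions: NBS, MeCN, 0 °C to rt
Reagents that add atoms: N-bromosuccinimide O=C1CCC(=O)N1Br
Why: electrophilic aromatic bromination; C2 is ortho to one benzyloxy group and para to the other, and the monobromide is deactivated toward a second bromination.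

Step 5
Reactants: 5 3,5-bis(benzyloxy)-2-bromo-4-methoxybenzaldehyde
Product: 6 3,5-bis(benzyloxy)-2-bromo-4-methoxy-1-[(E)-prop-1-en-1-yl]benzene
Conditions: 5-(ethylsulfonyl)-1-phenyl-1H-tetrazole, KN(SiMe3)2, DME, −60 °C to rt
Reagents that add atoms: 5-(ethylsulfonyl)-1-phenyl-1H-tetrazole CCS(=O)(=O)c1nnnn1-c1ccccc1
Why: Julia–Kocienski olefination gives the aryl-conjugated alkene with high E selectivity; residual Z isomer is removed by crystallisation.

Step 6
Reactants: 6 3,5-bis(benzyloxy)-2-bromo-4-methoxy-1-[(E)-prop-1-en-1-yl]benzene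
Product: 7 (2S,3S)-2-[3,5-bis(benzyloxy)-2-bromo-4-methoxyphenyl]-3-methyloxirane
Conditions: ent-Shi ketone (L-fructose-derived, 30 mol %), Oxone, K2CO3, Bu4NHSO4, MeCN–dimethoxymethane–aq. buffer (pH 10.5), 0 °C
Reagents that add atoms: potassium peroxymonosulfate (active part of Oxone) [K+].[O-]S(=O)(=O)OO
Why: Shi asymmetric epoxidation; the chiral dioxirane delivers oxygen through a spiro transition state to one face of the trans-alkene and sets both oxirane carbons as (S,S), the mirror image of the (R,R) sense the D-fructose ketone gives with trans-β-methylstyrene.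

Step 7
Reactants: 7 (2S,3S)-2-[3,5-bis(benzyloxy)-2-bromo-4-methoxyphenyl]-3-methyloxirane
Product: 8 (1R,2S)-1-(benzyloxy)-1-[3,5-bis(benzyloxy)-2-bromo-4-methoxyphenyl]propan-2-ol
Conditions: BnOH (10 equiv), BF3·OEt2 (10 mol %), CH2Cl2, −40 °C
Reagents that add atoms: benzyl alcohol OCc1ccccc1
Why: Lewis-acid-catalysed epoxide alcoholysis; BnOH attacks the activated benzylic carbon from the back (SN2-like, inversion to 1R) and leaves C2 (S) untouched, giving the erythro product. A free cation is disfavoured because the para-methoxy group is twisted out of conjugation by its two ortho neighbours and the ring carries bromine.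

Step 8
Reactants: 8 (1R,2S)-1-(benzyloxy)-1-[3,5-bis(benzyloxy)-2-bromo-4-methoxyphenyl]propan-2-ol
Product: 10 2,4-bis(benzyloxy)-6-[(1R,2S)-1-(benzyloxy)-2-hydroxypropyl]-3-methoxybenzoic acid, via dilithio species 9 (not isolated)
Conditions: n-BuLi (2.2 equiv), THF, −78 °C; CO2; cold 1 M HCl
Reagents that add atoms: carbon dioxide O=C=O
Why: the first equivalent of n-BuLi deprotonates the alcohol and the second effects bromine–lithium exchange; carboxylation of the aryllithium gives the acid without touching either stereocentre.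

Step 9
Reactants: 10 2,4-bis(benzyloxy)-6-[(1R,2S)-1-(benzyloxy)-2-hydroxypropyl]-3-methoxybenzoic acid
Product: 11 prop-2-en-1-yl 2,4-bis(benzyloxy)-6-[(1R,2S)-1-(benzyloxy)-2-hydroxypropyl]-3-methoxybenzoate
Conditions: allyl bromide, KHCO3, DMF, rt
Reagents that add atoms: allyl bromide C=CCBr
Why: SN2 O-alkylation of the carboxylate only (hydrogencarbonate does not deprotonate the alcohol); crude 10 is used at once so that it cannot lactonise.

Step 10
Reactants: 6 3,5-bis(benzyloxy)-2-bromo-4-methoxy-1-[(E)-prop-1-en-1-yl]benzene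
Product: 12 (2R,3R)-2-[3,5-bis(benzyloxy)-2-bromo-4-methoxyphenyl]-3-methyloxirane
Conditions: Shi ketone (D-fructose-derived, 30 mol %), Oxone, K2CO3, Bu4NHSO4, MeCN–dimethoxymethane–aq. buffer (pH 10.5), 0 °C
Reagents that add atoms: potassium peroxymonosulfate (active part of Oxone) [K+].[O-]S(=O)(=O)OO
Why: Shi asymmetric epoxidation with the natural-series ketone gives the (R,R)-epoxide by the same spiro transition state.

Step 11
Reactants: 12 (2R,3R)-2-[3,5-bis(benzyloxy)-2-bromo-4-methoxyphenyl]-3-methyloxirane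
Product: 13 (1S,2R)-1-(benzyloxy)-1-[3,5-bis(benzyloxy)-2-bromo-4-methoxyphenyl]propan-2-ol
Conditions: BnOH (10 equiv), BF3·OEt2 (10 mol %), CH2Cl2, −40 °C
Reagents that add atoms: benzyl alcohol OCc1ccccc1
Why: Lewis-acid-catalysed epoxide alcoholysis with inversion at the benzylic carbon (to 1S) and retention at C2 (R), as in step 7.

Step 12
Reactants: 13 (1S,2R)-1-(benzyloxy)-1-[3,5-bis(benzyloxy)-2-bromo-4-methoxyphenyl]propan-2-ol
Product: 14 tert-butyl{[(1S,2R)-1-(benzyloxy)-1-[3,5-bis(benzyloxy)-2-bromo-4-methoxyphenyl]propan-2-yl]oxy}dimethylsilane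
Conditions: TBSCl, imidazole, DMF, rt
Reagents that add atoms: tert-butyldimethylsilyl chloride CC(C)(C)[Si](C)(C)Cl
Why: silyl ether formation masks the C2 hydroxyl so that this half can only act as the acid partner in step 14.

Step 13
Reactants: 14 tert-butyl{[(1S,2R)-1-(benzyloxy)-1-[3,5-bis(benzyloxy)-2-bromo-4-methoxyphenyl]propan-2-yl]oxy}dimethylsilane
Product: 16 2,4-bis(benzyloxy)-6-[(1S,2R)-1-(benzyloxy)-2-[(tert-butyldimethylsilyl)oxy]propyl]-3-methoxybenzoic acid, via aryllithium 15 (not isolated)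
Conditions: n-BuLi (1.1 equiv), THF, −78 °C; CO2; cold 1 M HCl
Reagents that add atoms: carbon dioxide O=C=O
Why: bromine–lithium exchange followed by carboxylation; silyl and benzyl ethers are stable at −78 °C.

Step 14
Reactants: 11 allyl ester alcohol (1R,2S); 16 silyl-protected acid (1S,2R)
Product: 17 (1R,2R)-1-(benzyloxy)-1-{3,5-bis(benzyloxy)-4-methoxy-2-[(prop-2-en-1-yloxy)carbonyl]phenyl}propan-2-yl 2,4-bis(benzyloxy)-6-[(1S,2R)-1-(benzyloxy)-2-[(tert-butyldimethylsilyl)oxy]propyl]-3-methoxybenzoate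
Conditions: PPh3, DIAD, toluene, 0 °C to rt
Reagents that add atoms: none
Why: Mitsunobu esterification, the standard way to esterify di-ortho-substituted benzoic acids; the carboxylate of 16 displaces the oxyphosphonium of 11 in an SN2 step, inverting C2 of 11 from S to R (erythro to threo).

Step 15
Reactants: 17 silyl-protected diester
Product: 18 (1R,2R)-1-(benzyloxy)-1-{3,5-bis(benzyloxy)-4-methoxy-2-[(prop-2-en-1-yloxy)carbonyl]phenyl}propan-2-yl 2,4-bis(benzyloxy)-6-[(1S,2R)-1-(benzyloxy)-2-hydroxypropyl]-3-methoxybenzoate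
Conditions: HF·pyridine, pyridine, THF, 0 °C to rt
Reagents that add atoms: none
Why: fluoride-induced silyl ether cleavage under mildly acidic conditions that spare both esters and all benzyl ethers.

Step 16
Reactants: 18 hydroxy diester
Product: 19 2,4-bis(benzyloxy)-6-[(1R,2R)-1-(benzyloxy)-2-({2,4-bis(benzyloxy)-6-[(1S,2R)-1-(benzyloxy)-2-hydroxypropyl]-3-methoxybenzoyl}oxy)propyl]-3-methoxybenzoic acid
Conditions: Pd(PPh3)4 (5 mol %), morpholine, THF, rt
Reagents that add atoms: none
Why: Tsuji–Trost deallylation; zerovalent palladium ionises the allyl ester to a π-allyl complex that morpholine captures, under neutral conditions that do not trigger lactonisation.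

Step 17
Reactants: 19 seco acid
Product: 20 hexabenzyl meso diolide: 12-membered head-to-tail dilactone of a (1R,2R) and a (1S,2S) 2,4-bis(benzyloxy)-6-[1-(benzyloxy)-2-hydroxypropyl]-3-methoxybenzoic acid unit, each C2 oxygen acylated by the carboxyl of the other unit
Conditions: PPh3, DIAD, toluene (2 mM, slow addition of 19), 0 °C to rt
Reagents that add atoms: none
Why: Mitsunobu macrolactonisation under high dilution; the carboxylate displaces the activated C2 hydroxyl with inversion (R to S), which closes the 12-membered ring and makes the centrosymmetric, achiral meso compound. Diastereomers arising from the minor enantiomers of 11 and 16 are removed by crystallisation.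

Step 18
Reactants: 20 hexabenzyl meso diolide
Product: 21 meso diolide hexol: 12-membered head-to-tail dilactone of a (1R,2R) and a (1S,2S) 6-(1,2-dihydroxypropyl)-2,4-dihydroxy-3-methoxybenzoic acid unit (achiral)
Conditions: H2 (1 atm), Pd(OH)2/C, EtOAc–MeOH, rt
Reagents that add atoms: none
Why: catalytic hydrogenolysis of all six O-benzyl groups; the two ring-bound secondary benzylic C–O bonds are shielded by the ortho lactone carbonyl and react far more slowly, so the reaction is stopped after six equivalents of H2.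

Step 19
Reactants: 21 meso diolide hexol
Product: 23 CNP0086623.3 (target), via ortho-quinone 22 (not isolated)
Conditions: [Cu(MeCN)4]PF6 (20 mol %), enantiopure sparteine (22 mol %, of the handedness required for 23), Et3N (1 equiv), O2 (1 atm), THF–acetone, −78 to −40 °C; then aq. Na2S2O4 (pH 6), 0 °C
Reagents that add atoms: dioxygen O=O
Why: Proposed new method: enantiotopic-ring-selective, tyrosinase-type ortho-hydroxylation of a meso bis-phenol. Monovalent copper, the chiral diamine and O2 form a side-on peroxo dicopper species that binds the C4' phenolate (para to the lactone carbonyl). It transfers one oxygen electrophilically to C5', the only free ring position, giving ortho-quinone 22; dithionite reduces 22 to the catechol. The two arenes of 21 are mirror images, each next to a benzylic carbinol of opposite configuration that can act as a second contact to the copper core, so the chiral oxidant meets two diastereomeric transition states (a kinetic resolution within one molecule) and oxygenates only the ring next to the (R)-carbinol. Any minor enantiomer is consumed faster by a second hydroxylation, which raises the ee of 23. Closest known reaction types: catalytic aerobic ortho-oxygenation of phenols to ortho-quinones by diamine–copper–O2 tyrosinase mimics, and enantioselective hydroxylative dearomatisation of resorcinol-type phenols by sparteine–dicopper–dioxygen; desymmetrisation of a meso bis-phenol by such an oxygenation is not known.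

## Compound list

1 | methyl 3,5-dihydroxy-4-methoxybenzoate | COC(=O)c1cc(O)c(OC)c(O)c1 | starting material
2 | methyl 3,5-bis(benzyloxy)-4-methoxybenzoate | COC(=O)c1cc(OCc2ccccc2)c(OC)c(OCc2ccccc2)c1 | intermediate
3 | [3,5-bis(benzyloxy)-4-methoxyphenyl]methanol | OCc1cc(OCc2ccccc2)c(OC)c(OCc2ccccc2)c1 | intermediate
4 | 3,5-bis(benzyloxy)-4-methoxybenzaldehyde | O=Cc1cc(OCc2ccccc2)c(OC)c(OCc2ccccc2)c1 | intermediate
5 | 3,5-bis(benzyloxy)-2-bromo-4-methoxybenzaldehyde | O=Cc1cc(OCc2ccccc2)c(OC)c(OCc2ccccc2)c1Br | intermediate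
6 | 3,5-bis(benzyloxy)-2-bromo-4-methoxy-1-[(E)-prop-1-en-1-yl]benzene | C/C=C/c1cc(OCc2ccccc2)c(OC)c(OCc2ccccc2)c1Br | intermediate
7 | (2S,3S)-2-[3,5-bis(benzyloxy)-2-bromo-4-methoxyphenyl]-3-methyloxirane | C[C@@H]1O[C@H]1c1cc(OCc2ccccc2)c(OC)c(OCc2ccccc2)c1Br | intermediate
8 | (1R,2S)-1-(benzyloxy)-1-[3,5-bis(benzyloxy)-2-bromo-4-methoxyphenyl]propan-2-ol | C[C@H](O)[C@H](OCc1ccccc1)c1cc(OCc2ccccc2)c(OC)c(OCc2ccccc2)c1Br | intermediate
9 | dilithio species of 8 (lithium alkoxide, ring bromine replaced by lithium) | C[C@H](O[Li])[C@H](OCc1ccccc1)c1cc(OCc2ccccc2)c(OC)c(OCc2ccccc2)c1[Li] | intermediate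
10 | 2,4-bis(benzyloxy)-6-[(1R,2S)-1-(benzyloxy)-2-hydroxypropyl]-3-methoxybenzoic acid | C[C@H](O)[C@H](OCc1ccccc1)c1cc(OCc2ccccc2)c(OC)c(OCc2ccccc2)c1C(=O)O | intermediate
11 | prop-2-en-1-yl 2,4-bis(benzyloxy)-6-[(1R,2S)-1-(benzyloxy)-2-hydroxypropyl]-3-methoxybenzoate | C[C@H](O)[C@H](OCc1ccccc1)c1cc(OCc2ccccc2)c(OC)c(OCc2ccccc2)c1C(=O)OCC=C | intermediate
12 | (2R,3R)-2-[3,5-bis(benzyloxy)-2-bromo-4-methoxyphenyl]-3-methyloxirane | C[C@H]1O[C@@H]1c1cc(OCc2ccccc2)c(OC)c(OCc2ccccc2)c1Br | intermediate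
13 | (1S,2R)-1-(benzyloxy)-1-[3,5-bis(benzyloxy)-2-bromo-4-methoxyphenyl]propan-2-ol | C[C@@H](O)[C@@H](OCc1ccccc1)c1cc(OCc2ccccc2)c(OC)c(OCc2ccccc2)c1Br | intermediate
14 | tert-butyl{[(1S,2R)-1-(benzyloxy)-1-[3,5-bis(benzyloxy)-2-bromo-4-methoxyphenyl]propan-2-yl]oxy}dimethylsilane | C[C@@H](O[Si](C)(C)C(C)(C)C)[C@@H](OCc1ccccc1)c1cc(OCc2ccccc2)c(OC)c(OCc2ccccc2)c1Br | intermediate
15 | aryllithium from 14 (ring bromine replaced by lithium) | C[C@@H](O[Si](C)(C)C(C)(C)C)[C@@H](OCc1ccccc1)c1cc(OCc2ccccc2)c(OC)c(OCc2ccccc2)c1[Li] | intermediate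
16 | 2,4-bis(benzyloxy)-6-[(1S,2R)-1-(benzyloxy)-2-[(tert-butyldimethylsilyl)oxy]propyl]-3-methoxybenzoic acid | C[C@@H](O[Si](C)(C)C(C)(C)C)[C@@H](OCc1ccccc1)c1cc(OCc2ccccc2)c(OC)c(OCc2ccccc2)c1C(=O)O | intermediate
17 | (1R,2R)-1-(benzyloxy)-1-{3,5-bis(benzyloxy)-4-methoxy-2-[(prop-2-en-1-yloxy)carbonyl]phenyl}propan-2-yl 2,4-bis(benzyloxy)-6-[(1S,2R)-1-(benzyloxy)-2-[(tert-butyldimethylsilyl)oxy]propyl]-3-methoxybenzoate | C[C@@H](O[Si](C)(C)C(C)(C)C)[C@@H](OCc1ccccc1)c1cc(OCc2ccccc2)c(OC)c(OCc2ccccc2)c1C(=O)O[C@H](C)[C@H](OCc1ccccc1)c1cc(OCc2ccccc2)c(OC)c(OCc2ccccc2)c1C(=O)OCC=C | intermediate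
18 | (1R,2R)-1-(benzyloxy)-1-{3,5-bis(benzyloxy)-4-methoxy-2-[(prop-2-en-1-yloxy)carbonyl]phenyl}propan-2-yl 2,4-bis(benzyloxy)-6-[(1S,2R)-1-(benzyloxy)-2-hydroxypropyl]-3-methoxybenzoate | C[C@@H](O)[C@@H](OCc1ccccc1)c1cc(OCc2ccccc2)c(OC)c(OCc2ccccc2)c1C(=O)O[C@H](C)[C@H](OCc1ccccc1)c1cc(OCc2ccccc2)c(OC)c(OCc2ccccc2)c1C(=O)OCC=C | intermediate
19 | 2,4-bis(benzyloxy)-6-[(1R,2R)-1-(benzyloxy)-2-({2,4-bis(benzyloxy)-6-[(1S,2R)-1-(benzyloxy)-2-hydroxypropyl]-3-methoxybenzoyl}oxy)propyl]-3-methoxybenzoic acid | C[C@@H](O)[C@@H](OCc1ccccc1)c1cc(OCc2ccccc2)c(OC)c(OCc2ccccc2)c1C(=O)O[C@H](C)[C@H](OCc1ccccc1)c1cc(OCc2ccccc2)c(OC)c(OCc2ccccc2)c1C(=O)O | intermediate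
20 | hexabenzyl meso diolide: 12-membered head-to-tail dilactone of a (1R,2R) and a (1S,2S) 2,4-bis(benzyloxy)-6-[1-(benzyloxy)-2-hydroxypropyl]-3-methoxybenzoic acid unit | C[C@@H]1OC(=O)c2c(OCc3ccccc3)c(OC)c(OCc3ccccc3)cc2[C@@H](OCc2ccccc2)[C@@H](C)OC(=O)c2c(OCc3ccccc3)c(OC)c(OCc3ccccc3)cc2[C@@H]1OCc1ccccc1 | intermediate
21 | meso diolide hexol: 12-membered head-to-tail dilactone of a (1R,2R) and a (1S,2S) 6-(1,2-dihydroxypropyl)-2,4-dihydroxy-3-methoxybenzoic acid unit | C[C@@H]1OC(=O)c2c(O)c(OC)c(O)cc2[C@@H](O)[C@@H](C)OC(=O)c2c(O)c(OC)c(O)cc2[C@@H]1O | intermediate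
22 | ortho-quinone of 21: the arene next to the (R)-carbinol oxidised to the 4,5-dione (2-hydroxy-3-methoxy-4,5-dioxocyclohexa-1,6-diene ring) | C[C@@H]1OC(=O)C2=C(C(=O)C(=O)C(OC)=C2O)[C@@H](O)[C@@H](C)OC(=O)c2c(O)c(OC)c(O)cc2[C@@H]1O | intermediate
23 | CNP0086623.3: diolide in which ring B (2,4,5-trihydroxy-3-methoxy) carries the (1R,2R) side chain and ring A (2,4-dihydroxy-3-methoxy) the (1S,2S) side chain | C[C@@H]1OC(=O)c2c(O)c(OC)c(O)c(O)c2[C@@H](O)[C@@H](C)OC(=O)c2c(O)c(OC)c(O)cc2[C@@H]1O | target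

## Step count and risks

Total steps: 19. Longest linear sequence: 15 steps (steps 1–5, then 6–9 or 10–13, then 14–19).

**Risk 1: step 19 (the proposed new method).** Ring discrimination by the chiral copper–dioxygen species is unproven. A second hydroxylation, oxidation of the benzylic alcohols, or copper binding by the salicylate motif could also interfere.

Fallback with known chemistry, setting out from 8 and coming back at 23; ring B receives its oxygen before the coupling, so no desymmetrisation is needed: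
- NBS in MeCN brominates the last free ring position of 8 to give (1R,2S)-1-(benzyloxy)-1-[3,5-bis(benzyloxy)-2,6-dibromo-4-methoxyphenyl]propan-2-ol F1, whose two bromines are equivalent.
- n-BuLi (2.1 equiv, THF, −78 °C) gives the monolithiated lithium alkoxide F2. B(OMe)3 converts it into the dimethyl arylboronate F3, and H2O2/NaOH gives 4,6-bis(benzyloxy)-2-[(1R,2S)-1-(benzyloxy)-2-hydroxypropyl]-3-bromo-5-methoxyphenol F4.
- BnBr/K2CO3 in acetone benzylates only the phenol and gives (1R,2S)-1-(benzyloxy)-1-[2,3,5-tris(benzyloxy)-6-bromo-4-methoxyphenyl]propan-2-ol F5.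
- Bromine–lithium exchange and carboxylation as in step 8, through the dilithio species F6, give 2,4,5-tris(benzyloxy)-6-[(1R,2S)-1-(benzyloxy)-2-hydroxypropyl]-3-methoxybenzoic acid F7. Allyl bromide/KHCO3 gives its prop-2-en-1-yl ester F8.
- Mitsunobu coupling of F8 with 16 gives the 5-benzyloxy analogue of 17 F9. HF·pyridine gives the 5-benzyloxy analogue of 18 F10, and Pd(PPh3)4/morpholine gives the 5-benzyloxy analogue of 19 F11.
- Mitsunobu macrolactonisation gives the heptabenzyl ether of 23 F12, and hydrogenolysis (H2, Pd(OH)2/C) gives 23.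

**Risk 2: step 17 (Mitsunobu macrolactonisation).** It needs an SN2 displacement at a hindered secondary carbinol next to CH(OBn)Ar while closing a 12-membered ring. Elimination, acyl hydrazide formation and participation of the neighbouring ester carbonyl compete.

Fallback, setting out from 18 and coming back at 20: MsCl/Et3N converts 18 into the C2 methanesulfonate of 18 F13. Pd(PPh3)4/morpholine removes the allyl group to give the C2 methanesulfonate of 19 F14. Cs2CO3 in DMF (2 mM, 60 °C) then closes the ring by intramolecular displacement of the mesylate by the cesium carboxylate with inversion (Kruizinga–Kellogg alkylative macrolactonisation), giving 20. This replaces the redox condensation by a preformed leaving group and allows heating without phosphonium or hydrazide side reactions.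

**Risk 3: step 14 (intermolecular Mitsunobu esterification).** Both partners are hindered, and the ortho allyl ester of 11 may intercept the oxyphosphonium intermediate.

Fallback, setting out from 11 and coming back at 17: MsCl/Et3N gives the C2 methanesulfonate of 11 F15, which is heated with acid 16 and Cs2CO3 in DMF at 60 °C. The cesium carboxylate of 16 displaces the mesylate with inversion to give 17.

## Further compounds

F1 | step 19 | (1R,2S)-1-(benzyloxy)-1-[3,5-bis(benzyloxy)-2,6-dibromo-4-methoxyphenyl]propan-2-ol | C[C@H](O)[C@H](OCc1ccccc1)c1c(Br)c(OCc2ccccc2)c(OC)c(OCc2ccccc2)c1Br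
F2 | step 19 | monolithiated lithium alkoxide of F1 (one bromine replaced by lithium; not isolated) | C[C@H](O[Li])[C@H](OCc1ccccc1)c1c([Li])c(OCc2ccccc2)c(OC)c(OCc2ccccc2)c1Br
F3 | step 19 | dimethyl arylboronate from F2 (lithium alkoxide; not isolated) | C[C@H](O[Li])[C@H](OCc1ccccc1)c1c(B(OC)OC)c(OCc2ccccc2)c(OC)c(OCc2ccccc2)c1Br
F4 | step 19 | 4,6-bis(benzyloxy)-2-[(1R,2S)-1-(benzyloxy)-2-hydroxypropyl]-3-bromo-5-methoxyphenol | C[C@H](O)[C@H](OCc1ccccc1)c1c(O)c(OCc2ccccc2)c(OC)c(OCc2ccccc2)c1Br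
F5 | step 19 | (1R,2S)-1-(benzyloxy)-1-[2,3,5-tris(benzyloxy)-6-bromo-4-methoxyphenyl]propan-2-ol | C[C@H](O)[C@H](OCc1ccccc1)c1c(OCc2ccccc2)c(OCc2ccccc2)c(OC)c(OCc2ccccc2)c1Br
F6 | step 19 | dilithio species of F5 (lithium alkoxide, bromine replaced by lithium; not isolated) | C[C@H](O[Li])[C@H](OCc1ccccc1)c1c(OCc2ccccc2)c(OCc2ccccc2)c(OC)c(OCc2ccccc2)c1[Li]
F7 | step 19 | 2,4,5-tris(benzyloxy)-6-[(1R,2S)-1-(benzyloxy)-2-hydroxypropyl]-3-methoxybenzoic acid | C[C@H](O)[C@H](OCc1ccccc1)c1c(OCc2ccccc2)c(OCc2ccccc2)c(OC)c(OCc2ccccc2)c1C(=O)O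
F8 | step 19 | prop-2-en-1-yl 2,4,5-tris(benzyloxy)-6-[(1R,2S)-1-(benzyloxy)-2-hydroxypropyl]-3-methoxybenzoate | C[C@H](O)[C@H](OCc1ccccc1)c1c(OCc2ccccc2)c(OCc2ccccc2)c(OC)c(OCc2ccccc2)c1C(=O)OCC=C
F9 | step 19 | 5-benzyloxy analogue of 17 (extra benzyloxy group on the allyl ester ring, next to the side chain) | C[C@@H](O[Si](C)(C)C(C)(C)C)[C@@H](OCc1ccccc1)c1cc(OCc2ccccc2)c(OC)c(OCc2ccccc2)c1C(=O)O[C@H](C)[C@H](OCc1ccccc1)c1c(OCc2ccccc2)c(OCc2ccccc2)c(OC)c(OCc2ccccc2)c1C(=O)OCC=C
F10 | step 19 | 5-benzyloxy analogue of 18 | C[C@@H](O)[C@@H](OCc1ccccc1)c1cc(OCc2ccccc2)c(OC)c(OCc2ccccc2)c1C(=O)O[C@H](C)[C@H](OCc1ccccc1)c1c(OCc2ccccc2)c(OCc2ccccc2)c(OC)c(OCc2ccccc2)c1C(=O)OCC=C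
F11 | step 19 | 5-benzyloxy analogue of 19 | C[C@@H](O)[C@@H](OCc1ccccc1)c1cc(OCc2ccccc2)c(OC)c(OCc2ccccc2)c1C(=O)O[C@H](C)[C@H](OCc1ccccc1)c1c(OCc2ccccc2)c(OCc2ccccc2)c(OC)c(OCc2ccccc2)c1C(=O)O
F12 | step 19 | heptabenzyl ether of 23 (all five phenols and both benzylic hydroxyls benzylated) | C[C@@H]1OC(=O)c2c(OCc3ccccc3)c(OC)c(OCc3ccccc3)c(OCc3ccccc3)c2[C@@H](OCc2ccccc2)[C@@H](C)OC(=O)c2c(OCc3ccccc3)c(OC)c(OCc3ccccc3)cc2[C@@H]1OCc1ccccc1
F13 | step 17 | C2 methanesulfonate of 18 | C[C@@H](OS(C)(=O)=O)[C@@H](OCc1ccccc1)c1cc(OCc2ccccc2)c(OC)c(OCc2ccccc2)c1C(=O)O[C@H](C)[C@H](OCc1ccccc1)c1cc(OCc2ccccc2)c(OC)c(OCc2ccccc2)c1C(=O)OCC=C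
F14 | step 17 | C2 methanesulfonate of 19 | C[C@@H](OS(C)(=O)=O)[C@@H](OCc1ccccc1)c1cc(OCc2ccccc2)c(OC)c(OCc2ccccc2)c1C(=O)O[C@H](C)[C@H](OCc1ccccc1)c1cc(OCc2ccccc2)c(OC)c(OCc2ccccc2)c1C(=O)O
F15 | step 14 | C2 methanesulfonate of 11 | C[C@H](OS(C)(=O)=O)[C@H](OCc1ccccc1)c1cc(OCc2ccccc2)c(OC)c(OCc2ccccc2)c1C(=O)OCC=C
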